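With the cyclohexene ring numbered C1 (carrying C7H2OBz), C2 (vinyl CH), C3 (OBz) and C4–C6 (carbinols), the route rests on tracing the ring's only cis-diol, C4–OH/C5–OH, to an enzymatic dearomatisation. Toluene dioxygenase adds O2 across the ortho/meta bond of bromobenzene and so forms the C4–O and C5–O bonds as a single enantiomer in one operation; no ring is closed. The precursor is bromobenzene itself: its bromine marks C6 as a latent ketone and its diene becomes C1–C3. Singlet oxygen then relays the configuration to C3, a Baylis–Hillman reaction adds C7, and a hydroxyl-directed reduction from the freed C4/C5 diol sets C6.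

Key step: step 1

Assumption: a recombinant strain that expresses toluene dioxygenase without the cis-diol dehydrogenase is available; it is treated as a catalyst, not as a starting material. Ring positions in the steps use the target numbering given above. The target is the (3R,4R,5R,6S) isomer: O3 and O6 on one ring face, O4 and O5 on the other.

Step 1
Reactants: 1 bromobenzene
Product: 2 (1S,2S)-3-bromocyclohexa-3,5-diene-1,2-diol
Conditions: E. coli JM109(pDTG601) whole cells (toluene dioxygenase), IPTG, glucose feed, air, phosphate buffer pH 7, 35 °C; EtOAc extraction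
Reagents that add atoms: dioxygen O=O
Why: The Rieske-type non-haem iron oxygenase binds bromobenzene and O2 at its mononuclear iron, receives two electrons from NADH through its reductase and ferredoxin, and transfers both oxygen atoms to one face of the C2–C3 bond of the arene, so that the future C5–O and C4–O bonds form cis with loss of aromaticity. The closest known reaction type is the whole-cell toluene dioxygenase cis-dihydroxylation of monohalobenzenes, an established preparative biotransformation. No ring is closed. Both new stereocentres (1S,2S) are controlled by the enzyme pocket, which places the bromine-bearing carbon next to the oxidised bond and exposes a single arene face. The step needs 2,3-regioselectivity (not 3,4 or ipso), one absolute configuration and no onward oxidation; the first two are secured by the enzyme, since the substrate has no bias of its own, and the third by a host that carries the oxygenase genes but no diol dehydrogenase.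

Step 2
Reactants: 2 (1S,2S)-3-bromocyclohexa-3,5-diene-1,2-diol; 3 2,2-dimethoxypropane
Product: 4 (3aS,7aS)-4-bromo-2,2-dimethyl-3a,7a-dihydro-1,3-benzodioxole
Conditions: Me2C(OMe)2, p-TsOH·H2O (cat.), acetone, 0 °C to rt
Reagents that add atoms: 2,2-dimethoxypropane COC(C)(C)OC
Why: Acid-catalysed transketalisation (acetonide formation) is fast for the cis-1,2-diol and touches neither stereocentre, while the mild, nearly anhydrous conditions should avoid dehydration of the dienediol to a bromophenol.

Step 3
Reactants: 4 (3aS,7aS)-4-bromo-2,2-dimethyl-3a,7a-dihydro-1,3-benzodioxole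
Product: 7 (4R,5S,6S)-4-hydroxy-5,6-(isopropylidenedioxy)cyclohex-2-en-1-one, via bromo endoperoxide 5 (not isolated), via gem-bromohydrin 6 (not isolated)
Conditions: O2, TPP (cat.), hν (visible), CH2Cl2, −78 °C; then thiourea (2.5 equiv), MeOH, −78 °C to rt
Reagents that add atoms: dioxygen O=O
Why: Singlet oxygen should add in a [4+2] cycloaddition across C3 and C6 of the s-cis diene on the face away from the dioxolane, which sets C3–O trans to O4, and thiourea reduction of the O–O bond leaves a C6 gem-bromohydrin that expels HBr to the ketone, so the enone C6(=O)–C1=C2 with a free C3 carbinol results (singlet-oxygen Diels–Alder reaction followed by endoperoxide reduction).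

Step 4
Reactants: 7 (4R,5S,6S)-4-hydroxy-5,6-(isopropylidenedioxy)cyclohex-2-en-1-one; 8 formaldehyde
Product: 9 (4R,5S,6S)-4-hydroxy-2-(hydroxymethyl)-5,6-(isopropylidenedioxy)cyclohex-2-en-1-one
Conditions: HCHO (37% aq.), DMAP (0.3 equiv), THF/H2O, rt
Reagents that add atoms: formaldehyde C=O
Why: In this Morita–Baylis–Hillman reaction DMAP adds reversibly to C2 of the enone, the enolate is hydroxymethylated at C1 by formaldehyde and loss of DMAP restores the enone, so C7 is attached at the α-carbon without a new stereocentre, while the cis-fused dioxolane holds the enolisable C5 in its configuration.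

Step 5
Reactants: 9 (4R,5S,6S)-4-hydroxy-2-(hydroxymethyl)-5,6-(isopropylidenedioxy)cyclohex-2-en-1-one; 10 benzoyl chloride
Product: 11 [(3R,4S,5S)-3-(benzoyloxy)-4,5-(isopropylidenedioxy)-6-oxocyclohex-1-en-1-yl]methyl benzoate
Conditions: BzCl (2.5 equiv), pyridine, CH2Cl2, 0 °C
Reagents that add atoms: benzoyl chloride O=C(Cl)c1ccccc1
Why: O-Acylation with an acid chloride in pyridine (Einhorn conditions) should esterify the primary and the secondary allylic hydroxyl, and a more nucleophilic catalyst is left out so that the new primary allylic ester is not displaced in an SN2′ sense.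

Step 6
Reactants: 11 [(3R,4S,5S)-3-(benzoyloxy)-4,5-(isopropylidenedioxy)-6-oxocyclohex-1-en-1-yl]methyl benzoate
Product: 12 [(3R,4R,5S)-3-(benzoyloxy)-4,5-dihydroxy-6-oxocyclohex-1-en-1-yl]methyl benzoate
Conditions: TFA/H2O (4:1), 0 °C to rt
Reagents that add atoms: none
Why: Aqueous acid hydrolysis of the isopropylidene acetal should free the C4/C5 diol while the benzoates and the enone are inert to cold aqueous trifluoroacetic acid, and the short cold exposure limits acyl migration from O3 to O4.

Step 7
Reactants: 12 [(3R,4R,5S)-3-(benzoyloxy)-4,5-dihydroxy-6-oxocyclohex-1-en-1-yl]methyl benzoate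
Product: 13 [(3R,4R,5R,6S)-3-(benzoyloxy)-4,5,6-trihydroxycyclohex-1-en-1-yl]methyl benzoate (target)
Conditions: Me4NBH(OAc)3 (4 equiv), MeCN/AcOH (1:1), −30 to 0 °C
Reagents that add atoms: none
Why: In this Evans–Saksena hydroxyl-directed reduction the triacetoxyborohydride exchanges an acetate for the C4 hydroxyl (or the C5 hydroxyl on the same face) and delivers hydride intramolecularly to the ketone face that carries O4 and O5, so the new C6 hydroxyl should emerge anti to O4 and trans to O5 as the target requires, the reagent being too weak to reduce the ketone without this delivery or to touch the esters and the alkene.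

Compound list
1 | bromobenzene | Brc1ccccc1 | starting material
2 | (1S,2S)-3-bromocyclohexa-3,5-diene-1,2-diol | BrC1=CC=C[C@H](O)[C@@H]1O | intermediate
3 | 2,2-dimethoxypropane | COC(C)(C)OC | starting material
4 | (3aS,7aS)-4-bromo-2,2-dimethyl-3a,7a-dihydro-1,3-benzodioxole | BrC1=CC=C[C@H](OC(C)(C)O2)[C@@H]12 | intermediate
5 | bromo endoperoxide: 6-bromo-3,6-epidioxy-4,5-(isopropylidenedioxy)cyclohex-1-ene, O–O bridge on the face opposite the dioxolane | C1=C[C@@H](OO2)[C@H](OC(C)(C)O3)[C@H]3[C@]12Br | intermediate
6 | gem-bromohydrin: 6-bromo-4,5-(isopropylidenedioxy)cyclohex-1-ene-3,6-diol, both hydroxyls on the face opposite the dioxolane | C1=C[C@@H](O)[C@H](OC(C)(C)O2)[C@H]2[C@]1(O)Br | intermediate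
7 | (4R,5S,6S)-4-hydroxy-5,6-(isopropylidenedioxy)cyclohex-2-en-1-one | C1=C[C@@H](O)[C@H](OC(C)(C)O2)[C@H]2C1=O | intermediate
8 | formaldehyde | C=O | starting material
9 | (4R,5S,6S)-4-hydroxy-2-(hydroxymethyl)-5,6-(isopropylidenedioxy)cyclohex-2-en-1-one | OCC1=C[C@@H](O)[C@H](OC(C)(C)O2)[C@H]2C1=O | intermediate
10 | benzoyl chloride | O=C(Cl)c1ccccc1 | starting material
11 | [(3R,4S,5S)-3-(benzoyloxy)-4,5-(isopropylidenedioxy)-6-oxocyclohex-1-en-1-yl]methyl benzoate | O=C(OCC1=C[C@@H](OC(=O)c2ccccc2)[C@H](OC(C)(C)O3)[C@H]3C1=O)c1ccccc1 | intermediate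
12 | [(3R,4R,5S)-3-(benzoyloxy)-4,5-dihydroxy-6-oxocyclohex-1-en-1-yl]methyl benzoate | O=C(OCC1=C[C@@H](OC(=O)c2ccccc2)[C@H](O)[C@H](O)C1=O)c1ccccc1 | intermediate
13 | [(3R,4R,5R,6S)-3-(benzoyloxy)-4,5,6-trihydroxycyclohex-1-en-1-yl]methyl benzoate | O=C(OCC1=C[C@@H](OC(=O)c2ccccc2)[C@H](O)[C@H](O)[C@H]1O)c1ccccc1 | target

Total step count: 7. Longest linear sequence: 7 steps (1 → 2 → 4 → 7 → 9 → 11 → 12 → 13).

Steps most likely to fail

1. Step 7. Hydride delivery may be only partly intramolecular, so that attack from the face opposite the diol competes and the facial selectivity at C6 erodes; acyl migration in the acidic medium is a second concern. The fallback sets out from 11 and comes back to the route at 13; it replaces directed delivery by reduction, inversion and late deprotection. Luche reduction of 11 (NaBH4, CeCl3·7H2O, MeOH, −78 °C) should deliver hydride anti to the dioxolane and give the C6 alcohol cis to O5, [(3R,4S,5R,6R)-3-(benzoyloxy)-6-hydroxy-4,5-(isopropylidenedioxy)cyclohex-1-en-1-yl]methyl benzoate F1. A Mitsunobu reaction with chloroacetic acid (PPh3, DIAD, toluene, 0 °C to rt) should invert C6, the carboxylate entering on the open face anti to the dioxolane, and give [(3R,4S,5R,6S)-3-(benzoyloxy)-6-(chloroacetoxy)-4,5-(isopropylidenedioxy)cyclohex-1-en-1-yl]methyl benzoate F2. Thiourea with NaHCO3 in EtOH/THF at 50 °C should remove the chloroacetyl group without touching the benzoates and give [(3R,4S,5R,6S)-3-(benzoyloxy)-6-hydroxy-4,5-(isopropylidenedioxy)cyclohex-1-en-1-yl]methyl benzoate F3. Cold TFA/H2O then cleaves the acetonide to give 13.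

2. Step 4. The amine catalyst may instead promote enolisation towards C5 and β-elimination of the C4 oxygen, which leads to aromatisation, or the conjugate addition may stall on the γ-oxygenated enone. The fallback sets out from 7 and comes back at 9; it replaces the organocatalytic aldol by halogenation and cross-coupling. α-Iodination of the enone (I2, pyridine, CH2Cl2, rt) should give (4R,5S,6S)-4-hydroxy-2-iodo-5,6-(isopropylidenedioxy)cyclohex-2-en-1-one F4. Stille coupling with (tributylstannyl)methanol (Pd2(dba)3, AsPh3, CuI, NMP, 60 °C) then installs the hydroxymethyl group at C1 and gives 9.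

3. Step 6. Hydrolysis of an acetal that sits next to the carbonyl is slow, and under longer acid exposure the keto-diol may lose water across C4–C5 and then benzoic acid on the way to an aromatic ring. The fallback sets out from 11 and comes back at 12; it removes the ketone before the acid step so that this elimination path is closed. Luche reduction as above gives the C6 alcohol [(3R,4S,5R,6R)-3-(benzoyloxy)-6-hydroxy-4,5-(isopropylidenedioxy)cyclohex-1-en-1-yl]methyl benzoate F1 (the same compound as in the first fallback). TFA/H2O should then give the all-cis triol [(3R,4R,5R,6R)-3-(benzoyloxy)-4,5,6-trihydroxycyclohex-1-en-1-yl]methyl benzoate F5. Oxidation with activated MnO2 (CH2Cl2, rt), which is selective for the allylic C6 hydroxyl, should return the ketone 12.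

Further compounds
F1 | step 7 | [(3R,4S,5R,6R)-3-(benzoyloxy)-6-hydroxy-4,5-(isopropylidenedioxy)cyclohex-1-en-1-yl]methyl benzoate | O=C(OCC1=C[C@@H](OC(=O)c2ccccc2)[C@H](OC(C)(C)O3)[C@H]3[C@@H]1O)c1ccccc1
F2 | step 7 | [(3R,4S,5R,6S)-3-(benzoyloxy)-6-(chloroacetoxy)-4,5-(isopropylidenedioxy)cyclohex-1-en-1-yl]methyl benzoate | O=C(OCC1=C[C@@H](OC(=O)c2ccccc2)[C@H](OC(C)(C)O3)[C@H]3[C@H]1OC(=O)CCl)c1ccccc1
F3 | step 7 | [(3R,4S,5R,6S)-3-(benzoyloxy)-6-hydroxy-4,5-(isopropylidenedioxy)cyclohex-1-en-1-yl]methyl benzoate | O=C(OCC1=C[C@@H](OC(=O)c2ccccc2)[C@H](OC(C)(C)O3)[C@H]3[C@H]1O)c1ccccc1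
F4 | step 4 | (4R,5S,6S)-4-hydroxy-2-iodo-5,6-(isopropylidenedioxy)cyclohex-2-en-1-one | IC1=C[C@@H](O)[C@H](OC(C)(C)O2)[C@H]2C1=O
F5 | step 6 | [(3R,4R,5R,6R)-3-(benzoyloxy)-4,5,6-trihydroxycyclohex-1-en-1-yl]methyl benzoate | O=C(OCC1=C[C@@H](OC(=O)c2ccccc2)[C@H](O)[C@H](O)[C@@H]1O)c1ccccc1
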